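| flask | solid substrate | remark | time |
|---|---|---|---|
| Thursday's | 0.50 mM | run made earlier |  |
| Friday's | 0.75 mM | run made earlier |  |
| flask | 1.0 mM |  | 2.0 min |

| run | time / s | target / % | solid substrate / % |
|---|---|---|---|
| Thursday's | 15.0 | 3.4 | 73.8 |
| Thursday's | 30.0 | 12.9 | 52.4 |
| Thursday's | 50.0 | 28.6 | 24.5 |
| Thursday's | 60.0 | 35.7 | 12.0 |
| Thursday's | 80.0 | 53.0 | 0 |
| Thursday's | 90.0 | 58.3 | 0 |
| Friday's | 10.0 | 1.8 | 88.2 |
| Friday's | 12.0 | 2.0 | 86.1 |
| Friday's | 20.0 | 4.0 | 77.9 |
| Friday's | 40.0 | 13.7 | 59.1 |
| Friday's | 60.0 | 24.7 | 41.4 |
| Friday's | 90.0 | 42.5 | 16.1 |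

(each reading ± 0.5 percentage points)

- solid, in amounts per volume of the solution: solid substrate
- at the start none of the solid substrate is in solution

* the target standing at 2.0 min, as a percentage of the solid substrate charged
* the change that raises the amount of target at 2.0 min, in percent of the solid substrate charged most ("none" if none brings more than 2 percentage points) (beta / theta / none)
* amount of target at 2.0 min, in percent of the solid substrate charged, after theta

- beta: doubling the solubility of the solid substrate, all else as stated
- theta: doubling the dissolution coefficient of the solid substrate, all else as stated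

Between Thursday's run and Friday's run one quantity nearly holds although the charges differ: the solid substrate lost per second, counted in mM. Friday's run gives 0.00699 mM s⁻¹ over 90.0 s, and Thursday's run gives 0.00733 mM s⁻¹ over 60.0 s, about the same. This mean rate of loss, the charge minus the solid left, divided by the time, gives a bench rule: in these two runs the loss reads as zero order in the solid, and the rule takes the solid to last for the charge divided by the mean rate.

Thursday's run: border = 0.50 mM / 0.00699 mM s⁻¹ = 71.5 s

Flask: border = 1.0 mM / 0.00699 mM s⁻¹ = 143 s

Past its border the rule stops: Thursday's solid reads 12.0% at 60.0 s and 0% at 80.0 s. The flask is read at 0.839 of its border, so solid should remain.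

The mean hides a slowing, since Friday's loss runs at 0.00885 mM s⁻¹ at first and 0.00645 mM s⁻¹ late. For the flask at 2.0 min, the mean gives an estimate of 16.1% solid, and Friday's loss by 90.0 s followed by the late rate over the final 30.0 s gives an estimate of 17.7%.

At 60.0 s, where both runs still read solid, [target] also nearly agrees in mM: 0.179 mM on Thursday and 0.185 mM on Friday. This reckoning therefore lets the flask continue Friday's curve at its late mean gain:

[target] = 0.319 mM + 0.00445 mM s⁻¹ × 30.0 s, which is 45.2% of the charge.

The forecast, slightly above this reckoning, gives 46%, names beta as the best change and gives 59% after theta, holding that “Solid lasts past 2 min”.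

The flask gives 45.1% of target; beta is the best change, gaining 22 percentage points against 19 points for theta, and theta brings 64.2%.

    other conformer → isomer of the product (k = 0.747 s⁻¹)
    target ⇌ isomer of the product (K = 2.50, k = 5.19 × 10⁻⁴ s⁻¹)
    2 starting material → homo dimer (k = 0.0318 M⁻¹ s⁻¹)
    starting material ⇌ other conformer (K = 0.453, k = 0.00727 s⁻¹)
    starting material → target (k = 0.0224 s⁻¹)
    solid substrate ⇌ starting material, rate k6*(cs6 - [starting material]) while solid is left; crystals form when [starting material] > cs6 (solubility = 0.620 mM, k = 0.0152 s⁻¹)

The flask still holds 18.2% solid substrate at 2.00 min. Carried to the neighbour with 4.0 mM of solid substrate, the mean rate puts the border at 9.54 min and takes 21.0% of that charge, leaving 79.0%; that neighbour holds 79.6% solid substrate at 2.00 min.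

The runs are calculated from invented constants; scatter was added.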